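## The problem

The target joins two rings through one methylene group. Ring A is a cyclopentane in which C1 carries the CH2 link, C2 is the methyl carbinol, C3 and C4 are CH2 groups and C5 carries the isopropenyl group. Ring B is an enolized cyclohexanetrione with the link at C4', the isovaleryl group at C2' and a quaternary methyl/prenyl carbon at C6'. The join is therefore a single C–C bond between a doubly branched CH2 and a fully substituted ring carbon.

Ring A has three contiguous stereocenters: C5 (S), C1 (R) and C2 (S), with isopropenyl trans to the link and the hydroxyl cis to it. C5 can control C1 if C1 lies α to a carbonyl and settles trans. The C1 substituent can then direct the face from which a methyl group reaches C2. The fourth center, C6' of ring B, is insulated from ring A by the CH2 group; no relay is available, so it must be set by a reagent and checked on its own.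

The tertiary alcohol lies six atoms from an enol oxygen, so acid would close it to a cyclic ether or eliminate it. The isopropenyl and prenyl alkenes exclude hydrogenation, strong acid and electrophilic oxidants. The triketone is acidic and ambident, so ring B should be dearomatized last and under near-neutral conditions.

The feature that opens the route is that C2 is a ketone in disguise. C1 and C5 are then the α- and β-carbons of a cyclopentanone, and C3 and C4 carry no substituents. The C4–C5 bond can therefore be made by 4π electrocyclization of a divinyl ketone, with the leftover alkene placed at C3=C4 by a silyl group and later removed by conjugate reduction.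

## Retrosynthesis

**Prenyl–C6' bond (26 ⇒ 23 + 25).** The last cut removes the prenyl group and returns ring B to the aromatic acylphloroglucinol 23. Every ring carbon of 23 is substituted, so C-alkylation can only dearomatize. Of the two alkyl-bearing carbons, the methyl one is open and the other is shielded by the branched side chain. Cutting C6'–CH3 instead would call for an enantioselective methylation, for which no comparable handle exists. A π-allylpalladium electrophile from carbonate 25 (made from 24) allows a chiral ligand to choose the face. The forward step must deliver C- over O-alkylation, the linear prenyl isomer, and one face of the arene.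

**Aryl–CH2 bond (23 ⇒ 18 + 21).** The link carbon is taken back to the aldehyde of 18, and the arene 21 serves as the nucleophile. Alkylating 21 with a halide derived from 17 would be an SN2 reaction at a carbon branched on both sides and would compete with O-alkylation. The aldehyde route goes through o-quinone methide 22, which is reduced in the same flask. Arene 21 has one free position, so regiochemistry is automatic. The forward step must condense a hindered β-hydroxy aldehyde without epimerizing C1 or opening the ring by retro-aldol cleavage.

**Acyl–arene bond (21 ⇒ 19 + 20).** A Friedel–Crafts acylation. The two free positions of 19 are equivalent, so only mono-acylation has to be controlled.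

**Oxidation level and C2–CH3 bond (18 ⇒ 17 ⇒ 16 ⇒ 15).** The aldehyde comes from the primary alcohol of diol 17, which comes from silyl ether 16. The C2–CH3 bond is then cut to give ketone 15. Carrying the quaternary carbinol through the ring-forming step would remove the carbonyl that the ring synthesis needs. Adding methyl afterwards lets the C1 substituent choose the face. The forward addition must come anti to the silyloxymethyl group and must not enolize a β-silyloxy ketone.

**Ring alkene (15 ⇒ 13).** Ketone 15 is the conjugate-reduction product of enone 13 (through silyl enol ether 14). The alkene sits between the two carbons that are CH2 in the target, so no stereocenter is at stake. The forward step must leave the isopropenyl group alone.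

**Electrocyclic bond (13 ⇒ 12).** Cutting C3–C4 of 13 gives the acyclic, achiral trienone 12. The neighbouring option, conjugate addition of an isopropenyl metal to a 5-substituted cyclopentenone, would need that cyclopentenone in enantiopure form first. The electrocyclization makes the ring, sets C4 absolutely under catalyst control and lets C5 follow. The silyl group at C1 of 12 decides where the alkene ends up. All stereochemistry is removed at this cut.

**C4=C5 alkene of the trienone (12 ⇒ 10 ⇒ 7 + 8).** An aldol condensation. Aldol 10 is dehydrated through acetate 11, and 10 comes from the enolate 9 of ketone 7 and methacrolein 8. Ketone 7 enolizes on one side only. The forward sequence must give the (4E) alkene and must keep the β-silyloxy enolate from expelling silanolate.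

**Vinyl–carbonyl bond (7 ⇒ 3 + 4; 3 ⇒ 2 ⇒ 1).** Ketone 7 is the acylation product of vinyllithium 5 (from bromide 4) with the N-methoxy-N-methyl amide 3, through adduct 6. Amide 3 comes in two steps from hydroxy ester 1 through silyl ether 2. The bromide carries the (E) geometry and the silicon atom that the key step needs.

## Roads not taken

**Alternative 1:** Cut both the CH2–C1 bond and the C2–O bond at once. In the forward direction, oxidation of the ring-methyl triketone A2 (Ag2O, or anodically with a quinone mediator) would give an o-quinone methide. Its oxadiene would add across the trisubstituted alkene of cyclopentene A3 to give the cis-fused dihydropyran A1.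
- Merits: it is the most convergent of the four plans. Suprafacial addition fixes the cis relation of oxygen and link at C1/C2 without relying on a nucleophile's facial preference. On that point it is better than the chosen plan, which depends on the face selectivity of a methyl addition.
- Weak points: A1 is the cyclic enol ether of the target. Freeing the tertiary alcohol means breaking the O–C(sp2) bond of a hindered vinylogous ester, while acid would ionize the tertiary C–O bond and eliminate. The quinone methide must also choose the ring alkene of A3 over its isopropenyl group and over the prenyl group of A2, and must add anti to the isopropenyl group. A2 still needs its quaternary center set, and A3 needs its own asymmetric synthesis.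
- Comparison: the chosen plan is longer, but it never forms the ether and sets each center in a separate, checkable step.

**Alternative 2:** Cut the C1–C5 bond. The lithium enolate of aryl ketone A5 would attack the internal terminus of the π-allylpalladium unit formed from its allylic carbonate, closing the cyclopentane in a 5-exo sense to give A4.
- Merits: the carbinol center comes from linalool, so the absolute configuration needs no chiral catalyst and the methyl addition disappears. In this respect it is better than the chosen plan, whose absolute configuration depends on a chiral acid whose sense must be established.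
- Weak points: the enolate of A5 is β to a silyloxy group on a tertiary carbon and can expel it. The isopropenyl center is set irreversibly in the C–C bond-forming step, relative to a quaternary carbinol whose two faces differ only modestly. After the ring closure the aryl ketone must be reduced to CH2, three acetal groups removed with acid beside a tertiary silyl ether and an isopropenyl group, and the acyl and prenyl groups still installed.
- Comparison: the chosen plan carries no protecting groups on the arene and reaches the target in two steps after the fragments meet.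

**Alternative 3:** Cut two bonds of ring B. The kinetic methyl enolate of butanone A7 would be C-acylated by the acid chloride of the malonate half ester A8, and the derived dianion would close onto the methyl ester to give trione A6.
- Merits: the quaternary center is set early on a small molecule by desymmetrization of a malonate, with a configuration that can be verified before the fragments are joined. This is more secure than the chosen plan's late, catalyst-controlled prenylation next to remote stereocenters.
- Weak points: A7 still contains the whole of ring A and one extra carbon, so the cyclopentane problem is untouched. A hindered α,α-disubstituted acid chloride invites O-acylation. The ring closure attacks an ester on a quaternary carbon, where retro-Claisen cleavage competes. A6 still lacks the isovaleryl group.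
- Comparison: the chosen plan uses an arene that already holds all six ring carbons, and joins and dearomatizes it in two steps. The price is the reliance on catalyst control at C6'.

Key step: step 6

Assumption: the sense of induction of the chiral acid in step 6 and of the ligand in step 14 cannot be derived from these substrates alone; one antipode is written for each, and the mirror-image catalyst would be used if the first analysis shows the opposite sense.

## Route

Step 1
Reactants: 1 methyl 3-hydroxypropanoate
Product: 2 methyl 3-[(triisopropylsilyl)oxy]propanoate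
Conditions: TIPSCl, imidazole, DMF, 0 °C to rt
Reagents that add atoms: chlorotriisopropylsilane (TIPSCl), CC(C)[Si](Cl)(C(C)C)C(C)C
Why: Silylation of a primary alcohol; the TIPS ether is chosen to survive organolithium reagents, the acids of step 6 and CuH, and to be a poor leaving group in β-elimination.

Step 2
Reactants: 2 methyl 3-[(triisopropylsilyl)oxy]propanoate
Product: 3 N-methoxy-N-methyl-3-[(triisopropylsilyl)oxy]propanamide
Conditions: MeNH(OMe)·HCl, iPrMgCl, THF, −20 to 0 °C
Reagents that add atoms: N,O-dimethylhydroxylamine hydrochloride, CNOC.Cl
Why: Aminolysis of a methyl ester by the magnesium amide formed in the flask; β-silyloxy esters are standard substrates and should not eliminate at this temperature.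

Step 3
Reactants: 4 (E)-(2-bromovinyl)trimethylsilane; 3 N-methoxy-N-methyl-3-[(triisopropylsilyl)oxy]propanamide
Product: 7 (E)-5-[(triisopropylsilyl)oxy]-1-(trimethylsilyl)pent-1-en-3-one, via (E)-2-(trimethylsilyl)vinyllithium 5 (not isolated), via lithium hemiaminal adduct 6 (not isolated)
Conditions: 4, t-BuLi (2.0 equiv), Et2O, −78 °C; then 3, −78 to 0 °C; cold 1 M HCl
Reagents that add atoms: none
Why: Bromine–lithium exchange keeps the alkene geometry, and acylation by an N-methoxy-N-methyl amide stops at the ketone because chelated adduct 6 collapses only on quenching.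

Step 4
Reactants: 7 (E)-5-[(triisopropylsilyl)oxy]-1-(trimethylsilyl)pent-1-en-3-one; 8 methacrolein (2-methylprop-2-enal)
Product: 10 (E)-5-hydroxy-6-methyl-4-{[(triisopropylsilyl)oxy]methyl}-1-(trimethylsilyl)hepta-1,6-dien-3-one (mixture of diastereomers), via lithium enolate 9 (not isolated)
Conditions: LiN(iPr)2, THF, −78 °C; then 8, −78 °C; AcOH quench
Reagents that add atoms: none
Why: Aldol addition; 7 can enolize only at C4, lithium enolates add 1,2 to enals at low temperature, and both new stereocenters are removed in step 5, so the diastereomer mixture does not matter.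

Step 5
Reactants: 10 (E)-5-hydroxy-6-methyl-4-{[(triisopropylsilyl)oxy]methyl}-1-(trimethylsilyl)hepta-1,6-dien-3-one
Product: 12 (1E,4E)-6-methyl-4-{[(triisopropylsilyl)oxy]methyl}-1-(trimethylsilyl)hepta-1,4,6-trien-3-one, via acetate 11 (not isolated)
Conditions: Ac2O, Et3N, DMAP (cat.), CH2Cl2, 0 °C; then DBU, 0 °C to rt
Reagents that add atoms: none
Why: Acetylation and E1cB elimination (aldol condensation); the acetate avoids a labile allylic sulfonate, and the elimination should place the isopropenyl group trans to the carbonyl, the less strained (4E) arrangement.

Step 6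
Reactants: 12 (1E,4E)-6-methyl-4-{[(triisopropylsilyl)oxy]methyl}-1-(trimethylsilyl)hepta-1,4,6-trien-3-one
Product: 13 (4S,5S)-4-(prop-1-en-2-yl)-5-{[(triisopropylsilyl)oxy]methyl}cyclopent-2-en-1-one
Conditions: Zn(OTf)2 (5 mol%), (S)-6,6'-bis(2,4,6-triisopropylphenyl)-1,1'-spirobiindane-7,7'-diyl hydrogen phosphate (6 mol%), PhOH (1.1 equiv), ClCH2CH2Cl, 40 °C
Reagents that add atoms: none
Why: Silicon-directed Nazarov cyclization under cooperative Zn(OTf)2/chiral phosphoric acid catalysis; the closest known reaction type is the catalytic enantioselective silicon-directed Nazarov reaction of β-silyl divinyl ketones. Activation of the carbonyl of 12 gives a 3-oxypentadienyl cation (C1–C5) that the isopropenyl group at C5 stabilizes further and that the α-substituent at C4 holds in the reactive s-trans/s-trans shape. The five-membered ring closes by thermal conrotatory 4π electrocyclization, which forms the C1–C5 bond of 12 (C3–C4 of 13). The oxyallyl cation so formed is β to silicon on one side only, so the Me3Si group leaves to phenol, the alkene is fixed at C2=C3 of 13 and the new sp3 carbon is untouched; the remaining enol is then protonated at C5. C4 is set by the sense of conrotation, which the chiral phosphate paired with the cation decides, and with the (4E) geometry of 12 fixed each sense corresponds to one configuration. C5 is set by protonation and stays epimerizable through the enol, so it should settle trans to the isopropenyl group under thermodynamic control (any cis isomer also converges at ketone 15). The step needs alkene regiocontrol (silicon), torquoselectivity (catalyst) and five-ring closure in preference to reaction at the diene terminus, which the (4E) geometry secures by holding the isopropenyl group away from C1; the weakly acidic medium and the bulky TIPS ether are chosen to slow alkene migration into conjugation and loss of silanol.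

Step 7
Reactants: 13 (4S,5S)-4-(prop-1-en-2-yl)-5-{[(triisopropylsilyl)oxy]methyl}cyclopent-2-en-1-one
Product: 15 (2S,3S)-3-(prop-1-en-2-yl)-2-{[(triisopropylsilyl)oxy]methyl}cyclopentan-1-one, via silyl enol ether 14 (not isolated)
Conditions: [(Ph3P)CuH]6 (3 mol%), PhMe2SiH (1.5 equiv), toluene, rt; then 1 M HCl, THF, 0 °C
Reagents that add atoms: none
Why: CuH-catalyzed conjugate reduction (1,4-hydrosilylation) of an enone; the isolated 1,1-disubstituted alkene is not reduced, no stereocenter is formed, and the enol ether 14 lies away from C2 so that center is not exposed before mild hydrolysis.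

Step 8
Reactants: 15 (2S,3S)-3-(prop-1-en-2-yl)-2-{[(triisopropylsilyl)oxy]methyl}cyclopentan-1-one
Product: 16 (1S,2S,3S)-1-methyl-3-(prop-1-en-2-yl)-2-{[(triisopropylsilyl)oxy]methyl}cyclopentan-1-ol
Conditions: MeLi, CeCl3, THF, −78 °C
Reagents that add atoms: methyllithium, [Li]C
Why: 1,2-Addition of MeCeCl2, which is weakly basic and should not enolize the β-silyloxy ketone; the reagent should approach anti to the adjacent silyloxymethyl group, placing CH3 trans and OH cis to it and setting the carbinol center as (S).

Step 9
Reactants: 16 (1S,2S,3S)-1-methyl-3-(prop-1-en-2-yl)-2-{[(triisopropylsilyl)oxy]methyl}cyclopentan-1-ol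
Product: 17 (1S,2S,3S)-2-(hydroxymethyl)-1-methyl-3-(prop-1-en-2-yl)cyclopentan-1-ol
Conditions: Bu4NF, THF, 0 °C to rt
Reagents that add atoms: none
Why: Fluoride cleavage of a primary silyl ether; nothing else in 16 responds to fluoride.

Step 10
Reactants: 17 (1S,2S,3S)-2-(hydroxymethyl)-1-methyl-3-(prop-1-en-2-yl)cyclopentan-1-ol
Product: 18 (1R,2S,5S)-2-hydroxy-2-methyl-5-(prop-1-en-2-yl)cyclopentane-1-carbaldehyde
Conditions: TEMPO (10 mol%), PhI(OAc)2, CH2Cl2, rt
Reagents that add atoms: none
Why: Oxoammonium oxidation of the primary alcohol, stopping at the aldehyde; the tertiary alcohol and the alkene are inert, and the base-free medium should spare the α-center and the β-hydroxy aldehyde.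

Step 11
Reactants: 19 2,4,6-trihydroxytoluene (2-methylbenzene-1,3,5-triol); 20 3-methylbutanoyl chloride
Product: 21 3-methyl-1-(2,4,6-trihydroxy-3-methylphenyl)butan-1-one
Conditions: AlCl3, PhNO2/ClCH2CH2Cl, 50 °C
Reagents that add atoms: none
Why: Friedel–Crafts acylation; the two free positions of 19 are equivalent, and the first acyl group deactivates the ring towards a second.

Step 12
Reactants: 18 (1R,2S,5S)-2-hydroxy-2-methyl-5-(prop-1-en-2-yl)cyclopentane-1-carbaldehyde; 21 3-methyl-1-(2,4,6-trihydroxy-3-methylphenyl)butan-1-one
Product: 23 3-methyl-1-[2,4,6-trihydroxy-3-{[(1R,2S,5S)-2-hydroxy-2-methyl-5-(prop-1-en-2-yl)cyclopentyl]methyl}-5-methylphenyl]butan-1-one, via o-quinone methide 22 (not isolated)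
Conditions: L-proline (20 mol%), Hantzsch ester (1.2 equiv), THF, rt to 40 °C
Reagents that add atoms: none
Why: Three-component reductive alkylation: Knoevenagel-type condensation at the only free ring carbon of 21 gives quinone methide 22, which takes a hydride from the dihydropyridine at the exocyclic carbon and rearomatizes; no stereocenter is formed and the hydride donor does not reduce the aldehyde.

Step 13
Reactants: 24 3-methylbut-2-en-1-ol (prenol)
Product: 25 tert-butyl (3-methylbut-2-en-1-yl) carbonate
Conditions: Boc2O, DMAP (10 mol%), CH2Cl2, 0 °C to rt
Reagents that add atoms: di-tert-butyl dicarbonate (Boc2O), CC(C)(C)OC(=O)OC(=O)OC(C)(C)C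
Why: Acyl transfer to a primary allylic alcohol; the carbonate ionizes readily with zerovalent palladium and supplies its own base.

Step 14
Reactants: 23 3-methyl-1-[2,4,6-trihydroxy-3-{[(1R,2S,5S)-2-hydroxy-2-methyl-5-(prop-1-en-2-yl)cyclopentyl]methyl}-5-methylphenyl]butan-1-one; 25 tert-butyl (3-methylbut-2-en-1-yl) carbonate
Product: 26 (6S)-3,5-dihydroxy-4-{[(1R,2S,5S)-2-hydroxy-2-methyl-5-(prop-1-en-2-yl)cyclopentyl]methyl}-6-methyl-2-(3-methylbutanoyl)-6-(3-methylbut-2-en-1-yl)cyclohexa-2,4-dien-1-one (the target, CNP0139230.1)
Conditions: Pd2(dba)3 (2.5 mol%), (R,R)-N,N'-bis(2-diphenylphosphinobenzoyl)-1,2-diaminocyclohexane (7.5 mol%), THF, 0 °C to rt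
Reagents that add atoms: none
Why: Asymmetric allylic alkylation with dearomatization (Tsuji–Trost type): the phenolate formed by the liberated tert-butoxide attacks the unsubstituted terminus of the π-prenylpalladium complex through the methyl-bearing ring carbon, the other alkyl-bearing carbon being shielded by the branched side chain; the chiral ligand chooses the face of the arene and so sets the quaternary center, since the ring A centers are too far away to do so.

## Compound list

1 | methyl 3-hydroxypropanoate | COC(=O)CCO | starting material
2 | methyl 3-[(triisopropylsilyl)oxy]propanoate | COC(=O)CCO[Si](C(C)C)(C(C)C)C(C)C | intermediate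
3 | N-methoxy-N-methyl-3-[(triisopropylsilyl)oxy]propanamide | CON(C)C(=O)CCO[Si](C(C)C)(C(C)C)C(C)C | intermediate
4 | (E)-(2-bromovinyl)trimethylsilane | C[Si](C)(C)/C=C/Br | starting material
5 | (E)-2-(trimethylsilyl)vinyllithium | [Li]/C=C/[Si](C)(C)C | intermediate (not isolated)
6 | lithium (E)-3-[methoxy(methyl)amino]-5-[(triisopropylsilyl)oxy]-1-(trimethylsilyl)pent-1-en-3-olate | CON(C)C(O[Li])(CCO[Si](C(C)C)(C(C)C)C(C)C)/C=C/[Si](C)(C)C | intermediate (not isolated)
7 | (E)-5-[(triisopropylsilyl)oxy]-1-(trimethylsilyl)pent-1-en-3-one | C[Si](C)(C)/C=C/C(=O)CCO[Si](C(C)C)(C(C)C)C(C)C | intermediate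
8 | methacrolein (2-methylprop-2-enal) | CC(=C)C=O | starting material
9 | lithium (1E)-5-[(triisopropylsilyl)oxy]-1-(trimethylsilyl)penta-1,3-dien-3-olate | [Li]OC(=CCO[Si](C(C)C)(C(C)C)C(C)C)/C=C/[Si](C)(C)C | intermediate (not isolated)
10 | (E)-5-hydroxy-6-methyl-4-{[(triisopropylsilyl)oxy]methyl}-1-(trimethylsilyl)hepta-1,6-dien-3-one, mixture of diastereomers | C=C(C)C(O)C(CO[Si](C(C)C)(C(C)C)C(C)C)C(=O)/C=C/[Si](C)(C)C | intermediate
11 | 5-O-acetate of 10 | C=C(C)C(OC(C)=O)C(CO[Si](C(C)C)(C(C)C)C(C)C)C(=O)/C=C/[Si](C)(C)C | intermediate (not isolated)
12 | (1E,4E)-6-methyl-4-{[(triisopropylsilyl)oxy]methyl}-1-(trimethylsilyl)hepta-1,4,6-trien-3-one | C=C(C)/C=C(\CO[Si](C(C)C)(C(C)C)C(C)C)C(=O)/C=C/[Si](C)(C)C | intermediate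
13 | (4S,5S)-4-(prop-1-en-2-yl)-5-{[(triisopropylsilyl)oxy]methyl}cyclopent-2-en-1-one (trans) | C=C(C)[C@H]1C=CC(=O)[C@@H]1CO[Si](C(C)C)(C(C)C)C(C)C | intermediate
14 | {[(4S,5S)-4-(prop-1-en-2-yl)-5-{[(triisopropylsilyl)oxy]methyl}cyclopent-1-en-1-yl]oxy}dimethyl(phenyl)silane | C=C(C)[C@H]1CC=C(O[Si](C)(C)c2ccccc2)[C@@H]1CO[Si](C(C)C)(C(C)C)C(C)C | intermediate (not isolated)
15 | (2S,3S)-3-(prop-1-en-2-yl)-2-{[(triisopropylsilyl)oxy]methyl}cyclopentan-1-one (trans) | C=C(C)[C@H]1CCC(=O)[C@@H]1CO[Si](C(C)C)(C(C)C)C(C)C | intermediate
16 | (1S,2S,3S)-1-methyl-3-(prop-1-en-2-yl)-2-{[(triisopropylsilyl)oxy]methyl}cyclopentan-1-ol | C=C(C)[C@H]1CC[C@](C)(O)[C@@H]1CO[Si](C(C)C)(C(C)C)C(C)C | intermediate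
17 | (1S,2S,3S)-2-(hydroxymethyl)-1-methyl-3-(prop-1-en-2-yl)cyclopentan-1-ol | C=C(C)[C@H]1CC[C@](C)(O)[C@@H]1CO | intermediate
18 | (1R,2S,5S)-2-hydroxy-2-methyl-5-(prop-1-en-2-yl)cyclopentane-1-carbaldehyde | C=C(C)[C@H]1CC[C@](C)(O)[C@@H]1C=O | intermediate
19 | 2,4,6-trihydroxytoluene | Cc1c(O)cc(O)cc1O | starting material
20 | 3-methylbutanoyl chloride | CC(C)CC(Cl)=O | starting material
21 | 3-methyl-1-(2,4,6-trihydroxy-3-methylphenyl)butan-1-one | CC(C)CC(=O)c1c(O)cc(O)c(C)c1O | intermediate
22 | o-quinone methide from 18 and 21 (exocyclic alkylidene on the dearomatized ring, alkene geometry not defined) | C=C(C)[C@H]1CC[C@](C)(O)[C@@H]1C=C1C(=O)C(C)=C(O)C(C(=O)CC(C)C)=C1O | intermediate (not isolated)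
23 | 3-methyl-1-[2,4,6-trihydroxy-3-{[(1R,2S,5S)-2-hydroxy-2-methyl-5-(prop-1-en-2-yl)cyclopentyl]methyl}-5-methylphenyl]butan-1-one | C=C(C)[C@H]1CC[C@](C)(O)[C@@H]1Cc1c(O)c(C)c(O)c(C(=O)CC(C)C)c1O | intermediate
24 | 3-methylbut-2-en-1-ol | CC(C)=CCO | starting material
25 | tert-butyl (3-methylbut-2-en-1-yl) carbonate | CC(C)=CCOC(=O)OC(C)(C)C | intermediate
26 | (6S)-3,5-dihydroxy-4-{[(1R,2S,5S)-2-hydroxy-2-methyl-5-(prop-1-en-2-yl)cyclopentyl]methyl}-6-methyl-2-(3-methylbutanoyl)-6-(3-methylbut-2-en-1-yl)cyclohexa-2,4-dien-1-one | C=C(C)[C@H]1CC[C@](C)(O)[C@@H]1CC1=C(O)[C@](C)(CC=C(C)C)C(=O)C(C(=O)CC(C)C)=C1O | target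

## Step count and risks

Total: 14 steps. Longest linear sequence: 12 steps (steps 1–10, 12 and 14, from 1). Steps 11 and 13 are one-step side branches.

**Step 6 (key step).**
- What may go wrong: slow closure because the isopropenyl group delocalizes the cation; acid-induced migration of the ring alkene or the isopropenyl alkene into conjugation, which would erase C4; loss of silanol from the β-silyloxy ketone; insufficient torquoselectivity.
- Fallback: from 12, cyclization with stoichiometric FeCl3 (CH2Cl2, −30 °C), the classical silicon-directed protocol, would give the racemic trans-cyclopentenone F1. The enantiomers would then be separated by preparative chromatography on a chiral stationary phase, which brings the route back to 13.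

**Step 14.**
- What may go wrong: weak facial discrimination on a pentasubstituted arene whose stereocenters are remote; competing alkylation at oxygen or at the other alkyl-bearing carbon; attack at the substituted terminus of the prenyl unit.
- Fallback: from 23, base-mediated dearomative C-prenylation with prenyl bromide and NaOMe in MeOH at 0 °C, without any chiral control, would give 26 together with its C6 epimer F2. Separating the two diastereomers by preparative HPLC returns the route at 26.

**Step 12.**
- What may go wrong: slow condensation at a hindered aldehyde; epimerization of C1 through the enamine; retro-aldol opening or dehydration of the β-hydroxy aldehyde; tautomerization of the quinone methide to a vinyl arene before hydride transfer.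
- Fallback: from 17, both hydroxyls would be silylated (Et3SiOTf, 2,6-lutidine) to the bis(triethylsilyl) ether F3. Swern oxidation, which cleaves and oxidizes the primary triethylsilyl ether only, would give the silyloxy aldehyde F4. Reductive alkylation of 21 with F4 under the conditions of step 12 would pass through the silylated quinone methide F5 to the triethylsilyl ether F6, and HF·pyridine would bring the route back to 23.

**Step 8.**
- What may go wrong: poor facial selectivity, because the face anti to the silyloxymethyl group is the one that carries the isopropenyl group one carbon further on; enolization followed by loss of silanolate.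
- Fallback: from 15, Wittig methylenation (Ph3P=CH2) would give the methylidenecyclopentane F7, and fluoride would free the homoallylic alcohol F8. Hydroxyl-directed epoxidation (VO(acac)2, t-BuOOH) should deliver oxygen on the face of the CH2OH group to give the spiro-epoxide F9. LiAlH4 would open F9 at the CH2 terminus and bring the route back to 17.

**Step 4.**
- What may go wrong: E1cB loss of silanolate from the β-silyloxy enolate, or conjugate addition to the silyl enone; later, incomplete (E) selectivity in step 5.
- Fallback: the aldol would be moved to the amide stage. From 3, LiN(iPr)2 would give the lithium amide enolate F10, which with 8 gives the β-hydroxy amide F11. Mesylation (MsCl, Et3N) to the mesylate F12 and elimination with DBU would give the (E)-dienyl amide F13. Addition of vinyllithium 5 would give the lithium adduct F14, which on acidic quench comes back to the route at 12.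

## Further compounds

F1 | step 6 | racemic trans-4-(prop-1-en-2-yl)-5-{[(triisopropylsilyl)oxy]methyl}cyclopent-2-en-1-one (13 with its mirror image; the mirror image is drawn) | C=C(C)[C@@H]1C=CC(=O)[C@H]1CO[Si](C(C)C)(C(C)C)C(C)C
F2 | step 14 | (6R) epimer of 26 | C=C(C)[C@H]1CC[C@](C)(O)[C@@H]1CC1=C(O)[C@@](C)(CC=C(C)C)C(=O)C(C(=O)CC(C)C)=C1O
F3 | step 12 | bis(triethylsilyl) ether of 17 | C=C(C)[C@H]1CC[C@](C)(O[Si](CC)(CC)CC)[C@@H]1CO[Si](CC)(CC)CC
F4 | step 12 | triethylsilyl ether of 18 | C=C(C)[C@H]1CC[C@](C)(O[Si](CC)(CC)CC)[C@@H]1C=O
F5 | step 12 | triethylsilyl ether of 22 | C=C(C)[C@H]1CC[C@](C)(O[Si](CC)(CC)CC)[C@@H]1C=C1C(=O)C(C)=C(O)C(C(=O)CC(C)C)=C1O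
F6 | step 12 | triethylsilyl ether of 23 | C=C(C)[C@H]1CC[C@](C)(O[Si](CC)(CC)CC)[C@@H]1Cc1c(O)c(C)c(O)c(C(=O)CC(C)C)c1O
F7 | step 8 | triisopropyl{[trans-2-methylidene-5-(prop-1-en-2-yl)cyclopentyl]methoxy}silane | C=C(C)[C@H]1CCC(=C)[C@@H]1CO[Si](C(C)C)(C(C)C)C(C)C
F8 | step 8 | [trans-2-methylidene-5-(prop-1-en-2-yl)cyclopentyl]methanol | C=C(C)[C@H]1CCC(=C)[C@@H]1CO
F9 | step 8 | spiro-epoxide of F8 with the epoxide oxygen cis to CH2OH | C=C(C)[C@H]1CC[C@]2(OC2)[C@@H]1CO
F10 | step 4 | lithium enolate of 3 | CON(C)C(O[Li])=CCO[Si](C(C)C)(C(C)C)C(C)C
F11 | step 4 | 3-hydroxy-N-methoxy-N,4-dimethyl-2-{[(triisopropylsilyl)oxy]methyl}pent-4-enamide (mixture of diastereomers) | C=C(C)C(O)C(CO[Si](C(C)C)(C(C)C)C(C)C)C(=O)N(C)OC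
F12 | step 4 | methanesulfonate of F11 | C=C(C)C(OS(C)(=O)=O)C(CO[Si](C(C)C)(C(C)C)C(C)C)C(=O)N(C)OC
F13 | step 4 | (E)-N-methoxy-N,4-dimethyl-2-{[(triisopropylsilyl)oxy]methyl}penta-2,4-dienamide | C=C(C)/C=C(\CO[Si](C(C)C)(C(C)C)C(C)C)C(=O)N(C)OC
F14 | step 4 | lithium hemiaminal adduct of F13 and 5 | C=C(C)/C=C(\CO[Si](C(C)C)(C(C)C)C(C)C)C(O[Li])(N(C)OC)/C=C/[Si](C)(C)C
A1 | alternative 1 | cis-fused cyclopenta-dihydropyran cycloadduct (cyclic enol ether of 26) | C=C(C)[C@H]1CC[C@]2(C)OC3=C(C[C@H]12)C(O)=C(C(=O)CC(C)C)C(=O)[C@@]3(C)CC=C(C)C
A2 | alternative 1 | ring-methyl triketone (26 with CH3 in place of the cyclopentylmethyl group) | CC1=C(O)[C@](C)(CC=C(C)C)C(=O)C(C(=O)CC(C)C)=C1O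
A3 | alternative 1 | (S)-1-methyl-3-(prop-1-en-2-yl)cyclopent-1-ene | C=C(C)[C@H]1CCC(C)=C1
A4 | alternative 2 | aryl [2-(triethylsilyloxy)-2-methyl-5-(prop-1-en-2-yl)cyclopentyl] ketone with three methoxymethyl ethers | C=C(C)[C@H]1CC[C@](C)(O[Si](CC)(CC)CC)[C@@H]1C(=O)c1c(OCOC)c(C)c(OCOC)cc1OCOC
A5 | alternative 2 | acyclic aryl ketone with a terminal allylic methyl carbonate | COC(=O)OC/C(C)=C/CC[C@](C)(O[Si](CC)(CC)CC)CC(=O)c1c(OCOC)c(C)c(OCOC)cc1OCOC
A6 | alternative 3 | cyclopentylmethyl methyl prenyl cyclohexanetrione (enol form, no acyl group) | C=C(C)[C@H]1CC[C@](C)(O[Si](CC)(CC)CC)[C@@H]1CC1=C(O)[C@](C)(CC=C(C)C)C(=O)C=C1O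
A7 | alternative 3 | 4-[2-(triethylsilyloxy)-2-methyl-5-(prop-1-en-2-yl)cyclopentyl]butan-2-one | C=C(C)[C@H]1CC[C@](C)(O[Si](CC)(CC)CC)[C@@H]1CCC(C)=O
A8 | alternative 3 | methyl 2-(chlorocarbonyl)-2,5-dimethylhex-4-enoate (single enantiomer) | COC(=O)[C@](C)(CC=C(C)C)C(Cl)=O
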